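Assumption (chemistry): the ring carbons are numbered C1–C10 throughout as in the target (C1 allylic acetoxy carbon, C2=C3 with methyl on C3, C6/C7 epoxide carbons, C11 the formyl carbon on C7, C9 second acetoxy carbon, C10 isopropyl carbon). Compounds 1, 2, 5, 11 and 15 are taken as commercial.

## The problem

The target is a ten-membered carbocycle. It carries a ring-cis trisubstituted alkene (C2=C3), a trisubstituted epoxide (C6–C7) whose quaternary carbon bears a formyl group (C11), two secondary acetates (C1, C9) and an isopropyl group (C10). Closing a cyclodecane by C–C bond formation is penalised by transannular strain and entropy, so the ring is better revealed than closed. Of the five stereocentres, C1/C10/C9 are contiguous: both C–O bonds are cis to each other and trans to the isopropyl group. The C9/C10 pair can be set in an open chain, and the C9 hydroxyl, 1,3 to C1, can then direct the C1 carbinol. The epoxide carbons C6/C7 are remote from this triad, so nothing on the ring controls them reliably; reagent control through the C11 hydroxyl is needed. The α,β-epoxy aldehyde tolerates neither base nor nucleophiles, and a free C9 hydroxyl would close a lactol onto C11, so both acetates must be in place before the aldehyde is unveiled last. The enabling feature is that C1 and C7 lie 1,5 across the ring on both sides: a C1–C7 bond divides the ring into a cyclopentane (C1, C7–C10) and a cycloheptene (C1–C7). Because C1 is oxygenated and C6/C7 are at the alkene level, O–C1–C7–C6–X is a Grob array.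

## Retrosynthesis

**34 ⇒ 33 ⇒ 32 (C–O bonds at C11, C6, C7).** The aldehyde and the epoxide go first. Target 34 is the oxidation product of epoxy alcohol 33, which comes from primary allylic alcohol 32 by tartrate-controlled epoxidation. This order keeps the fragile epoxy aldehyde out of every other step and uses the C11 hydroxyl as the only handle that carries reagent control to the remote C6=C7 face. The forward reaction must leave the C2=C3 alkene, which has no free allylic hydroxyl, untouched.

**32 ⇒ 31 ⇒ 30 ⇒ 28 ⇒ 27 (C1–H bond, protecting groups).** Diacetate 32 is traced through silyl ether 31 to the syn-1,3-diol 30, and 30 to β-hydroxy enone 28 by removing the C1 hydride. The C1–O/C9–O cis relation is the signature of a chelation-controlled syn reduction, preferable to an undirected reduction whose facial bias in a flexible ten-membered ring cannot be predicted. This requires two silyl groups of different lability in dienone 27: tert-butyldimethylsilyl on C9 (off first) and tert-butyldiphenylsilyl on C11 (kept until the acetates are on).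

**27 ⇒ 25 (C1–C7 bond, key disconnection).** Reconnecting C1 to C7 and placing a mesylate on C6 turns the cyclodecadienone into the cis-fused hydroazulenol 25.
- The neighbouring choice, a C1–C6 bond giving a decalin, would need a tertiary leaving group on C7 next to C11 and is harder to build and to ionise cleanly.
- The medium ring becomes a fused 5/7 bicycle made by ordinary ring chemistry. The stereocentres C1, C6 and C7 are relays that vanish in the fragmentation.
- The forward step needs the C6–OMs bond antiperiplanar to C1–C7 and the correct C6/C7 relative configuration, which alone decides the geometry of the C6=C7 alkene.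

**25 ⇒ 24 ⇒ 23 ⇒ 22 ⇒ 20 (functional groups, then C1–C2).** Mesylate 25 comes from triol 23 through silyl ether 24, and 23 from ester 22. Cutting the C1–C2 bond of 22 gives keto ester 20, which carries a (Z)-vinyl iodide. Closing the seven-membered ring from a tether on C7 onto the adjacent ketone delivers the vinyl group to the face the tether occupies. Cis fusion and the C1 configuration therefore follow from C7, and the alkene geometry is fixed in the iodide. A metathesis closure at C2=C3 would instead need an intermolecular vinyl addition to C1 of uncertain facial sense.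

**20 ⇒ 10 + 18 (C6–C7).** An aldol cut separates β-keto ester 10 from iodoenal 18. It creates the quaternary C7 and the C6 carbinol in one convergent step and halves the molecule. The step must deliver the right C6/C7 relative configuration. The face of C7 relative to C9/C10 is secondary, because the C7-epimeric series, if it carries the same C6/C7 relation, fragments to the same dienone 27.

**10 ⇒ 8 ⇒ 7 ⇒ 4 + 5 (C1–C7 of the cyclopentanone, C9–C10); 4 ⇒ 1 + 2.** The cyclopentanone is opened at the ketone–α-carbon bond to imide ester 8. Its silyl ether comes from aldol adduct 7, and 7 from acyl oxazolidinone 4 and aldehyde 5. A shorter entry, acid rearrangement of a furyl carbinol to the trans-4-hydroxy-5-isopropylcyclopentenone, was weighed against this. It gives racemic material, needs a resolution of unpredictable sense, and then a conjugate reduction–acylation. The auxiliary aldol sets C9 and C10 with known absolute sense and leads straight to the β-keto ester.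

**18 ⇒ 17 ⇒ 14 + 15; 14 ⇒ 13 ⇒ 11.** The enal comes from ester 17, made by alkylating the enolate of 15 with allylic bromide 14. Bromide 14 derives from iodo alcohol 13, whose (Z) geometry comes from hydroxyl-directed carbomagnesiation of propargyl alcohol 11.

## Roads not taken

**Alternative 1: [2,3]-Wittig ring contraction (cut C1–C10).** A thirteen-membered bis-allylic ether A2, with the ring oxygen between C1 and the future isopropenyl CH2, would be lithiated at C1 with excess n-BuLi and rearranged to the isopropenyl triol A1.
- Merits: the key step forms a skeletal bond and both the C1 and C10 stereocentres, and delivers the C1 hydroxyl directly. The chosen plan's key step builds neither a bond nor a stereocentre and needs a later ketone reduction. In these respects this road is better.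
- Weak points: two competing α-oxy allylic positions can be metalated. The syn/anti outcome at C1/C10 and its relation to the existing C9 centre depend on a macrocyclic transition state that cannot be predicted. The hydroxyls travel as alkoxides. A2 itself requires a macro-etherification under dilution. The isopropenyl group must afterwards be reduced in the presence of two ring alkenes.
- Comparison: the chosen plan sets C9/C10 by an aldol of established sense and C1 by chelation, each in a separate, checkable operation.

**Alternative 2: palladium–zinc umpolung allylation (cut C8–C9).** The open-chain aldehyde allylic chloride A4 would be converted by Pd(PPh3)4 (zerovalent palladium) and Et2Zn into an allylzinc that adds to the C9 aldehyde, giving the ten-membered homoallylic alcohol A3 with an exocyclic methylene on C7.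
- Merits: it is convergent, and A3 leaves the three oxygens differently protected. The preset C6 oxygen can relay the epoxide configuration (directed epoxidation of the exocyclic alkene, then Payne rearrangement) without a reagent-controlled epoxidation on a medium ring. That is an advantage over the chosen plan, whose late epoxidation depends on tartrate control.
- Weak points: the ten-membered ring is closed by C–C bond formation, with the attendant dilution, oligomerisation and protonation of the allylzinc. The new C9 centre is controlled only by the adjacent C10 centre in a strained cyclic transition state. A4 needs three stereocentres (C1, C10, C6) made independently, and the Payne relay adds steps.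
- Comparison: the chosen plan avoids any closure of the medium ring and needs only one stereochemical operation before the bicycle exists.

**Alternative 3: Ramberg–Bäcklund contraction (cut C2=C3).** An eleven-membered sulfone acetonide A6 with sulfur between C2 and C3 would be halogenated in situ (CBr2F2, KOH on Al2O3) and extrude SO2 to give the diene acetonide A5.
- Merits: ring closure by sulfide formation is among the easier macrocyclisations. A5 already carries the C1/C9 syn diol, so no late ketone reduction is needed. The small ring strongly favours the cis alkene. On these points this road is as good as or better than the chosen one.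
- Weak points: the alkene geometry is biased by strain rather than dictated by mechanism. A6 requires C1, C9, C10 and the C6=C7 alkene to be assembled in an open chain before an eleven-membered closure, which makes a longer linear sequence. The strongly basic halogenating medium must spare the allylic silyl ether.
- Comparison: in the chosen plan the C6=C7 geometry is stereospecific, and the second alkene is held cis by a seven-membered ring from the outset.

Key step: step 14

## Route

Step 1
Reactants: 1 (S)-4-benzyloxazolidin-2-one; 2 3-methylbutanoyl chloride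
Product: 4 (S)-4-benzyl-3-(3-methylbutanoyl)oxazolidin-2-one, via lithium amide 3 (not isolated)
Conditions: n-BuLi, THF, −78 °C; then 2, −78 → 0 °C
Reagents that add atoms: none
Why: N-acylation of the lithiated oxazolidinone by the acid chloride is the standard way to load this auxiliary; no stereocentre is touched.

Step 2
Reactants: 4 (S)-4-benzyl-3-(3-methylbutanoyl)oxazolidin-2-one; 5 methyl 4-oxobutanoate
Product: 7 methyl (4R,5S)-5-[(S)-4-benzyl-2-oxooxazolidine-3-carbonyl]-4-hydroxy-6-methylheptanoate, via boron enolate 6 (not isolated)
Conditions: Bu2BOTf, iPr2NEt, CH2Cl2, 0 °C; then 5, −78 → 0 °C; pH 7 buffer, MeOH, H2O2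
Reagents that add atoms: none
Why: Auxiliary-controlled syn aldol through the (Z)-boron enolate and a Zimmerman–Traxler chair; the (S)-benzyl auxiliary sets C10 (S) and C9 (R), the syn pair that becomes trans on the ring. The methyl ester of 5 is inert to the boron enolate, and the crude hydroxy ester is silylated at once to forestall γ-lactonisation.

Step 3
Reactants: 7 syn-aldol adduct
Product: 8 methyl (4R,5S)-5-[(S)-4-benzyl-2-oxooxazolidine-3-carbonyl]-4-[(tert-butyldimethylsilyl)oxy]-6-methylheptanoate
Conditions: TBSOTf, 2,6-lutidine, CH2Cl2, −78 → 0 °C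
Reagents that add atoms: tert-butyldimethylsilyl trifluoromethanesulfonate, CC(C)(C)[Si](C)(C)OS(=O)(=O)C(F)(F)F
Why: Silylation of a hindered secondary alcohol with the silyl triflate; the non-nucleophilic base leaves imide and ester intact.

Step 4
Reactants: 8 silylated aldol adduct
Product: 10 methyl (3S,4R)-4-[(tert-butyldimethylsilyl)oxy]-2-oxo-3-(propan-2-yl)cyclopentane-1-carboxylate, via sodium ester enolate 9 (not isolated)
Conditions: NaN(SiMe3)2 (2.1 equiv), THF, −78 → −20 °C; aq. NH4Cl
Reagents that add atoms: none
Why: Dieckmann-type (intramolecular Claisen) acylation: the ester CH2 is deprotonated in preference to the α-branched imide C–H, which is shielded by allylic strain, and the enolate attacks the exocyclic imide carbonyl 5-exo-trig with loss of the oxazolidinone anion. The product is held as its stabilised enolate, which protects the β-silyloxy ketone from elimination; C10 is not enolised, and trans is in any case the more stable arrangement.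

Step 5
Reactants: 11 prop-2-yn-1-ol
Product: 13 (Z)-3-iodo-2-methylprop-2-en-1-ol, via cyclic vinylmagnesium alkoxide 12 (not isolated)
Conditions: MeMgBr (3 equiv), CuI (10 mol %), THF, −20 °C → rt; then I2, −78 → 0 °C
Reagents that add atoms: methylmagnesium bromide, C[Mg]Br; iodine, II
Why: Copper-catalysed, alkoxide-directed carbomagnesiation puts methyl on the internal carbon and magnesium cis to the CH2O group in a five-membered chelate; iodinolysis with retention gives the (Z)-iodide, which fixes the C2=C3 geometry.

Step 6
Reactants: 13 (Z)-3-iodo-2-methylprop-2-en-1-ol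
Product: 14 (Z)-3-bromo-1-iodo-2-methylprop-1-ene
Conditions: CBr4, PPh3, CH2Cl2, 0 °C
Reagents that add atoms: carbon tetrabromide, BrC(Br)(Br)Br
Why: Appel bromination of a primary allylic alcohol under neutral conditions; the vinyl iodide and its geometry are unaffected.

Step 7
Reactants: 14 (Z)-3-bromo-1-iodo-2-methylprop-1-ene; 15 tert-butyl acetate
Product: 17 tert-butyl (Z)-5-iodo-4-methylpent-4-enoate, via lithium enolate 16 (not isolated)
Conditions: LiN(iPr)2, THF, −78 °C; then 14, −78 → −30 °C
Reagents that add atoms: none
Why: SN2 alkylation of a stable ester enolate by a reactive primary allylic bromide forms the C4–C5 bond; the vinyl iodide is inert to the enolate.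

Step 8
Reactants: 17 tert-butyl (Z)-5-iodo-4-methylpent-4-enoate
Product: 18 (Z)-5-iodo-4-methylpent-4-enal
Conditions: iBu2AlH, CH2Cl2, −78 °C; aq. Rochelle salt
Reagents that add atoms: none
Why: Partial reduction of the bulky ester stops at the tetrahedral aluminate at −78 °C and releases the aldehyde on work-up.

Step 9
Reactants: 10 β-keto ester; 18 (Z)-5-iodo-4-methylpent-4-enal
Product: 20 methyl (1S,3S,4R)-4-[(tert-butyldimethylsilyl)oxy]-1-[(1R,4Z)-1-hydroxy-5-iodo-4-methylpent-4-en-1-yl]-2-oxo-3-(propan-2-yl)cyclopentane-1-carboxylate, via titanium enolate 19 (not isolated)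
Conditions: TiCl4, Et3N, CH2Cl2, −78 °C; then 18, −78 °C; aq. NH4Cl at −78 °C
Reagents that add atoms: none
Why: Aldol addition of a chelated titanium enolate of a 2-substituted β-keto ester creates the quaternary C7 and the C6 carbinol. The aldehyde, bound to titanium above the planar chelate, should approach the face opposite the C10 isopropyl group with its chain over the ester oxygen rather than over the ring carbon that carries the isopropyl group, which gives the C6/C7 relation shown. The cold quench keeps the adduct from reverting.

Step 10
Reactants: 20 aldol adduct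
Product: 22 methyl (1S,2R,3aS,4R,8aS)-2-[(tert-butyldimethylsilyl)oxy]-4,8a-dihydroxy-7-methyl-1-(propan-2-yl)-1,2,3,3a,4,5,6,8a-octahydroazulene-3a-carboxylate, via vinylchromium species 21 (not isolated)
Conditions: CrCl2 (8 equiv), NiCl2 (5 mol %), DMSO, rt → 40 °C
Reagents that add atoms: none
Why: Intramolecular Nozaki–Hiyama–Kishi reaction: zerovalent nickel inserts into the C–I bond, the vinyl group passes to trivalent chromium and adds to the neighbouring ketone to close the seven-membered ring. The tether on C7 can only reach the ketone face it occupies, so the ring fusion is cis and C1 is set by C7. Ester, free hydroxyl, silyl ether and alkene geometry are tolerated.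

Step 11
Reactants: 22 bicyclic diol ester
Product: 23 (1S,2R,3aS,4R,8aS)-2-[(tert-butyldimethylsilyl)oxy]-3a-(hydroxymethyl)-7-methyl-1-(propan-2-yl)-1,2,3,3a,4,5,6,8a-octahydroazulene-4,8a-diol
Conditions: LiAlH4, THF, 0 °C
Reagents that add atoms: none
Why: Hydride reduction of the ester to the primary alcohol (C11). Removing the carbonyl from C7 ensures that the later ring opening cannot run through a stepwise retro-aldol–elimination that would lose the alkene geometry.

Step 12
Reactants: 23 triol
Product: 24 (1S,2R,3aS,4R,8aS)-2-[(tert-butyldimethylsilyl)oxy]-3a-{[(tert-butyldiphenylsilyl)oxy]methyl}-7-methyl-1-(propan-2-yl)-1,2,3,3a,4,5,6,8a-octahydroazulene-4,8a-diol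
Conditions: TBDPSCl, imidazole, DMF, 0 °C → rt
Reagents that add atoms: tert-butyl(chloro)diphenylsilane, CC(C)(C)[Si](Cl)(c1ccccc1)c1ccccc1
Why: Silylation with a bulky chlorosilane selects the primary hydroxyl over the hindered secondary and the tertiary ones. The diphenyl silyl ether is chosen because it resists both 1,3-migration to an alkoxide and the later acid cleavage of the C9 silyl ether.

Step 13
Reactants: 24 diol
Product: 25 (1S,2R,3aS,4R,8aS)-2-[(tert-butyldimethylsilyl)oxy]-3a-{[(tert-butyldiphenylsilyl)oxy]methyl}-8a-hydroxy-7-methyl-1-(propan-2-yl)-1,2,3,3a,4,5,6,8a-octahydroazulen-4-yl methanesulfonate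
Conditions: MsCl, Et3N, CH2Cl2, −20 → 0 °C
Reagents that add atoms: methanesulfonyl chloride, CS(=O)(=O)Cl
Why: Sulfonylation through sulfene reaches the hindered secondary hydroxyl while the tertiary bridgehead hydroxyl stays free. The mesylate is used without prolonged storage.

Step 14
Reactants: 25 hydroazulenol mesylate
Product: 27 (2Z,6E,9R,10S)-9-[(tert-butyldimethylsilyl)oxy]-7-{[(tert-butyldiphenylsilyl)oxy]methyl}-3-methyl-10-(propan-2-yl)cyclodeca-2,6-dien-1-one, via potassium alkoxide 26 (not isolated)
Conditions: KOtBu (1.1 equiv), THF, 0 °C → rt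
Reagents that add atoms: none
Why: Deprotonation of the tertiary C1 hydroxyl gives alkoxide 26; its oxygen lone pair pushes into the C1–C7 bond, which lies antiperiplanar to the pseudo-equatorial C6–OMs bond and expels mesylate in a concerted Grob (Wharton-type) fragmentation of a cyclic 1,3-diol monosulfonate, the closest known reaction type. No ring is closed and no stereocentre is created: the ten-membered ring appears because the bond shared by the five- and seven-membered rings is cut, so no closure mode and no dilution are involved. The selectivity needed is the ring-cis geometry of the new C6=C7 bond (E by the sequence rule because of the CH2O substituent). It is fixed by the C6/C7 relative configuration from steps 9 and 10: with the mesylate cis to the C7–C8 bond and trans to the silyloxymethyl group, C5 and C8 are gauche in the antiperiplanar conformer and end up cis on the alkene. That conformer is also the preferred one, since it puts the bulky silyloxymethyl group equatorial on the cycloheptene. Fragmentation must outrun formation of a strained bridged oxetane, and the product must not meet excess base, which could eliminate the β-silyloxy group or epimerise C10; hence about one equivalent of base at 0 °C and a silyl ether rather than a free hydroxyl on C11. The C2=C3 alkene keeps the cis geometry imposed by the seven-membered ring.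

Step 15
Reactants: 27 silylated cyclodecadienone
Product: 28 (2Z,6E,9R,10S)-7-{[(tert-butyldiphenylsilyl)oxy]methyl}-9-hydroxy-3-methyl-10-(propan-2-yl)cyclodeca-2,6-dien-1-one
Conditions: HF·pyridine, pyridine, THF, 0 °C → rt
Reagents that add atoms: none
Why: Selective desilylation: the secondary tert-butyldimethylsilyl ether is cleaved by buffered HF well before the primary tert-butyldiphenylsilyl ether, and the mildly acidic medium avoids base-induced dehydration of the β-hydroxy ketone.

Step 16
Reactants: 28 β-hydroxy enone
Product: 30 (1S,2Z,6E,9R,10S)-7-{[(tert-butyldiphenylsilyl)oxy]methyl}-3-methyl-10-(propan-2-yl)cyclodeca-2,6-diene-1,9-diol (route numbering), via diethylborinate 29 (not isolated)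
Conditions: Et2BOMe, THF/MeOH (4:1), −78 °C; NaBH4, −78 °C; AcOH, then MeOH co-evaporation
Reagents that add atoms: none
Why: Narasaka–Prasad reduction: the C9 borinate chelates the ketone in a half-chair and external hydride adds axially, on the face away from the axial isopropyl group, to give the 1,3-syn diol and set C1 (S). The β,β-disubstituted enone and the activated, chelated carbonyl favour 1,2- over 1,4-reduction.

Step 17
Reactants: 30 syn-1,3-diol
Product: 31 (1S,2Z,6E,9R,10S)-7-{[(tert-butyldiphenylsilyl)oxy]methyl}-3-methyl-10-(propan-2-yl)cyclodeca-2,6-diene-1,9-diyl diacetate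
Conditions: Ac2O, DMAP, pyridine, CH2Cl2, rt
Reagents that add atoms: acetic anhydride, CC(=O)OC(C)=O
Why: DMAP-catalysed acylation of both secondary alcohols. Installing the acetates now removes the C9 hydroxyl that would otherwise trap the future aldehyde as a lactol.

Step 18
Reactants: 31 diacetate silyl ether
Product: 32 (1S,2Z,6E,9R,10S)-7-(hydroxymethyl)-3-methyl-10-(propan-2-yl)cyclodeca-2,6-diene-1,9-diyl diacetate
Conditions: Bu4NF, AcOH, THF, 0 °C → rt
Reagents that add atoms: none
Why: Fluoride desilylation buffered with acetic acid frees the primary allylic alcohol without acetate cleavage or acyl migration.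

Step 19
Reactants: 32 primary allylic alcohol
Product: 33 (1R,3R,4S,5S,6Z,10R)-1-(hydroxymethyl)-7-methyl-4-(propan-2-yl)-11-oxabicyclo[8.1.0]undec-6-ene-3,5-diyl diacetate
Conditions: Ti(OiPr)4 (0.3 equiv), D-(−)-diethyl tartrate (0.36 equiv), t-BuOOH, 4 Å MS, CH2Cl2, −20 °C
Reagents that add atoms: tert-butyl hydroperoxide, CC(C)(C)OO
Why: Sharpless asymmetric epoxidation: only the alkene with a free allylic hydroxyl binds titanium, so C6=C7 reacts and C2=C3 does not. The substrate belongs to the favourable class with no substituent cis to the carbinol carbon. By the empirical face rule the D-(−)-tartrate delivers oxygen to the face that gives the C6/C7 configuration of the target; the cis ring geometry of the alkene is carried into the epoxide.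

Step 20
Reactants: 33 epoxy alcohol
Product: 34 (1S,3R,4S,5S,6Z,10R)-1-formyl-7-methyl-4-(propan-2-yl)-11-oxabicyclo[8.1.0]undec-6-ene-3,5-diyl diacetate
Conditions: Dess–Martin periodinane, NaHCO3, CH2Cl2, 0 °C → rt
Reagents that add atoms: none
Why: Dess–Martin oxidation under buffered, non-nucleophilic conditions converts the primary alcohol into the aldehyde without opening the epoxide or touching the acetates; the quaternary α-carbon cannot epimerise.

## Compound list

1 | (S)-4-benzyloxazolidin-2-one | O=C1N[C@@H](Cc2ccccc2)CO1 | starting material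
2 | 3-methylbutanoyl chloride | CC(C)CC(Cl)=O | starting material
3 | (S)-4-benzyl-3-lithiooxazolidin-2-one (not isolated) | O=C1N([Li])[C@@H](Cc2ccccc2)CO1 | intermediate
4 | (S)-4-benzyl-3-(3-methylbutanoyl)oxazolidin-2-one | CC(C)CC(=O)N1C(=O)OC[C@@H]1Cc1ccccc1 | intermediate
5 | methyl 4-oxobutanoate | COC(=O)CCC=O | starting material
6 | (Z)-dibutylboron enolate of 4 (not isolated) | CC(C)/C=C(\OB(CCCC)CCCC)N1C(=O)OC[C@@H]1Cc1ccccc1 | intermediate
7 | methyl (4R,5S)-5-[(S)-4-benzyl-2-oxooxazolidine-3-carbonyl]-4-hydroxy-6-methylheptanoate | COC(=O)CC[C@@H](O)[C@@H](C(=O)N1C(=O)OC[C@@H]1Cc1ccccc1)C(C)C | intermediate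
8 | methyl (4R,5S)-5-[(S)-4-benzyl-2-oxooxazolidine-3-carbonyl]-4-[(tert-butyldimethylsilyl)oxy]-6-methylheptanoate | COC(=O)CC[C@@H](O[Si](C)(C)C(C)(C)C)[C@@H](C(=O)N1C(=O)OC[C@@H]1Cc1ccccc1)C(C)C | intermediate
9 | sodium enolate of the methyl ester of 8 (not isolated) | COC(O[Na])=CC[C@@H](O[Si](C)(C)C(C)(C)C)[C@@H](C(=O)N1C(=O)OC[C@@H]1Cc1ccccc1)C(C)C | intermediate
10 | methyl (3S,4R)-4-[(tert-butyldimethylsilyl)oxy]-2-oxo-3-(propan-2-yl)cyclopentane-1-carboxylate (C1 epimers and enol) | COC(=O)C1C[C@@H](O[Si](C)(C)C(C)(C)C)[C@H](C(C)C)C1=O | intermediate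
11 | prop-2-yn-1-ol | C#CCO | starting material
12 | 3-methyl-2,5-dihydro-1,2-oxamagnesole, cyclic vinylmagnesium alkoxide (not isolated) | CC1=C[Mg]OC1 | intermediate
13 | (Z)-3-iodo-2-methylprop-2-en-1-ol | OC/C(C)=C\I | intermediate
14 | (Z)-3-bromo-1-iodo-2-methylprop-1-ene | BrC/C(C)=C\I | intermediate
15 | tert-butyl acetate | CC(=O)OC(C)(C)C | starting material
16 | lithium enolate of tert-butyl acetate (not isolated) | C=C(O[Li])OC(C)(C)C | intermediate
17 | tert-butyl (Z)-5-iodo-4-methylpent-4-enoate | CC(C)(C)OC(=O)CC/C(C)=C\I | intermediate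
18 | (Z)-5-iodo-4-methylpent-4-enal | O=CCC/C(C)=C\I | intermediate
19 | trichlorotitanium enolate of 10 (not isolated) | COC(=O)C1=C(O[Ti](Cl)(Cl)Cl)[C@@H](C(C)C)[C@H](O[Si](C)(C)C(C)(C)C)C1 | intermediate
20 | methyl (1S,3S,4R)-4-[(tert-butyldimethylsilyl)oxy]-1-[(1R,4Z)-1-hydroxy-5-iodo-4-methylpent-4-en-1-yl]-2-oxo-3-(propan-2-yl)cyclopentane-1-carboxylate (side chain trans to isopropyl) | I/C=C(/C)CC[C@@H](O)[C@@]1(C(=O)OC)C[C@@H](O[Si](C)(C)C(C)(C)C)[C@H](C(C)C)C1=O | intermediate
21 | vinylchromium dichloride derived from 20 (not isolated) | Cl[Cr](Cl)/C=C(/C)CC[C@@H](O)[C@@]1(C(=O)OC)C[C@@H](O[Si](C)(C)C(C)(C)C)[C@H](C(C)C)C1=O | intermediate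
22 | methyl (1S,2R,3aS,4R,8aS)-2-[(tert-butyldimethylsilyl)oxy]-4,8a-dihydroxy-7-methyl-1-(propan-2-yl)-1,2,3,3a,4,5,6,8a-octahydroazulene-3a-carboxylate (cis-fused; 8a-OH, ester and isopropyl on one face, silyloxy on the other, 4-OH trans to the ester) | O[C@]12C=C(C)CC[C@@H](O)[C@@]1(C(=O)OC)C[C@@H](O[Si](C)(C)C(C)(C)C)[C@@H]2C(C)C | intermediate
23 | (1S,2R,3aS,4R,8aS)-2-[(tert-butyldimethylsilyl)oxy]-3a-(hydroxymethyl)-7-methyl-1-(propan-2-yl)-1,2,3,3a,4,5,6,8a-octahydroazulene-4,8a-diol | O[C@]12C=C(C)CC[C@@H](O)[C@@]1(CO)C[C@@H](O[Si](C)(C)C(C)(C)C)[C@@H]2C(C)C | intermediate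
24 | (1S,2R,3aS,4R,8aS)-2-[(tert-butyldimethylsilyl)oxy]-3a-{[(tert-butyldiphenylsilyl)oxy]methyl}-7-methyl-1-(propan-2-yl)-1,2,3,3a,4,5,6,8a-octahydroazulene-4,8a-diol | O[C@]12C=C(C)CC[C@@H](O)[C@@]1(CO[Si](c3ccccc3)(c3ccccc3)C(C)(C)C)C[C@@H](O[Si](C)(C)C(C)(C)C)[C@@H]2C(C)C | intermediate
25 | (1S,2R,3aS,4R,8aS)-2-[(tert-butyldimethylsilyl)oxy]-3a-{[(tert-butyldiphenylsilyl)oxy]methyl}-8a-hydroxy-7-methyl-1-(propan-2-yl)-1,2,3,3a,4,5,6,8a-octahydroazulen-4-yl methanesulfonate (key-step precursor) | O[C@]12C=C(C)CC[C@@H](OS(C)(=O)=O)[C@@]1(CO[Si](c3ccccc3)(c3ccccc3)C(C)(C)C)C[C@@H](O[Si](C)(C)C(C)(C)C)[C@@H]2C(C)C | intermediate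
26 | potassium 8a-alkoxide of 25 (not isolated) | [K]O[C@]12C=C(C)CC[C@@H](OS(C)(=O)=O)[C@@]1(CO[Si](c3ccccc3)(c3ccccc3)C(C)(C)C)C[C@@H](O[Si](C)(C)C(C)(C)C)[C@@H]2C(C)C | intermediate
27 | (2Z,6E,9R,10S)-9-[(tert-butyldimethylsilyl)oxy]-7-{[(tert-butyldiphenylsilyl)oxy]methyl}-3-methyl-10-(propan-2-yl)cyclodeca-2,6-dien-1-one (both ring alkenes cis in the ring; key-step product) | O=C1/C=C(/C)CC/C=C(CO[Si](c2ccccc2)(c2ccccc2)C(C)(C)C)\C[C@@H](O[Si](C)(C)C(C)(C)C)[C@@H]1C(C)C | intermediate
28 | (2Z,6E,9R,10S)-7-{[(tert-butyldiphenylsilyl)oxy]methyl}-9-hydroxy-3-methyl-10-(propan-2-yl)cyclodeca-2,6-dien-1-one | O=C1/C=C(/C)CC/C=C(CO[Si](c2ccccc2)(c2ccccc2)C(C)(C)C)\C[C@@H](O)[C@@H]1C(C)C | intermediate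
29 | C9 O-diethylboryl derivative of 28 (not isolated) | O=C1/C=C(/C)CC/C=C(CO[Si](c2ccccc2)(c2ccccc2)C(C)(C)C)\C[C@@H](OB(CC)CC)[C@@H]1C(C)C | intermediate
30 | (1S,2Z,6E,9R,10S)-7-{[(tert-butyldiphenylsilyl)oxy]methyl}-3-methyl-10-(propan-2-yl)cyclodeca-2,6-diene-1,9-diol (route numbering; hydroxyls cis, both trans to isopropyl) | O[C@H]1/C=C(/C)CC/C=C(CO[Si](c2ccccc2)(c2ccccc2)C(C)(C)C)\C[C@@H](O)[C@@H]1C(C)C | intermediate
31 | (1S,2Z,6E,9R,10S)-7-{[(tert-butyldiphenylsilyl)oxy]methyl}-3-methyl-10-(propan-2-yl)cyclodeca-2,6-diene-1,9-diyl diacetate | CC(=O)O[C@H]1/C=C(/C)CC/C=C(CO[Si](c2ccccc2)(c2ccccc2)C(C)(C)C)\C[C@@H](OC(C)=O)[C@@H]1C(C)C | intermediate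
32 | (1S,2Z,6E,9R,10S)-7-(hydroxymethyl)-3-methyl-10-(propan-2-yl)cyclodeca-2,6-diene-1,9-diyl diacetate | CC(=O)O[C@H]1/C=C(/C)CC/C=C(CO)\C[C@@H](OC(C)=O)[C@@H]1C(C)C | intermediate
33 | (1R,3R,4S,5S,6Z,10R)-1-(hydroxymethyl)-7-methyl-4-(propan-2-yl)-11-oxabicyclo[8.1.0]undec-6-ene-3,5-diyl diacetate | CC(=O)O[C@H]1/C=C(/C)CC[C@H]2O[C@@]2(CO)C[C@@H](OC(C)=O)[C@@H]1C(C)C | intermediate
34 | (1S,3R,4S,5S,6Z,10R)-1-formyl-7-methyl-4-(propan-2-yl)-11-oxabicyclo[8.1.0]undec-6-ene-3,5-diyl diacetate (CNP0145766.3) | CC(=O)O[C@H]1/C=C(/C)CC[C@H]2O[C@@]2(C=O)C[C@@H](OC(C)=O)[C@@H]1C(C)C | target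

## Step count and risk

Total: 20 steps. Longest linear sequence: 16 steps (steps 1–4 and 9–20, from 1); the side branch to 18 is steps 5–8.

**Step 14 (key step).** The alkoxide may fail to fragment cleanly: closure of a bridged oxetane, silyl migration from the C11 oxygen to the alkoxide, or base-induced loss of the β-silyloxy group from the product ketone could compete, because the product is itself base-sensitive. Fallback: open the bicycle by a retro-aldol instead. Starting from diol 24, Dess–Martin oxidation of the C6 hydroxyl gives the β-hydroxy ketone F1. KN(SiMe3)2 triggers retro-aldol cleavage of the C1–C7 bond, and the resulting ring enolate is trapped with PhNTf2 as the ten-membered enol triflate F2. Reduction of the triflate with Pd(OAc)2, PPh3, Bu3N and HCO2H replaces it by hydrogen and rejoins the route at 27.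

**Step 9.** The aldol may proceed with poor simple diastereoselection at C6, and the hindered quaternary adduct may revert, because a chelated 1,3-dicarbonyl enolate offers two six-membered transition states of similar energy. Fallback: set C6 after the ring is closed. Starting from 10 and 18, the aldol is run without relying on its C6 selectivity, giving 20 together with its C6 epimer F3. Chromium-mediated closure as in step 10 gives 22 and its C4 epimer F4. Dess–Martin oxidation of the mixture converges on one keto ester F5, and reduction with Me4NBH(OAc)3, in which the tertiary hydroxyl delivers hydride internally (Evans–Saksena anti reduction), returns only 22.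

**Step 10.** Addition of the vinylchromium species to a hindered ketone may be too slow, so that protonation of the organometallic or reduction of the iodide takes over; ketones are much poorer acceptors than aldehydes in this reaction. Fallback: an anionic Barbier-type closure on a protected substrate. Starting from 20, silylation (Et3SiCl, imidazole) gives the triethylsilyl ether F6. Iodine–lithium exchange with t-BuLi at −100 °C lets the vinyllithium add to the adjacent ketone faster than to the ester, giving the protected bicycle F7. Mild acid methanolysis (pyridinium p-toluenesulfonate, MeOH) removes the triethylsilyl group and rejoins the route at 22.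

**Step 4.** Enolisation may be unselective, or attack on the hindered imide carbonyl may be slow, leading to elimination of the silyloxy group or cleavage inside the oxazolidinone ring. Fallback: remove the auxiliary first and close the ring under thermodynamic control. Starting from 8, LiOH/H2O2 gives the acid F8, Me3SiCHN2 gives the dimethyl ester F9, and a classical Dieckmann condensation (KOtBu, THF) returns 10. Only closure through C7 leaves an enolisable β-keto ester, so the equilibrium drains to 10.

**Step 16.** The chelate may not form or may not control the face in the ten-membered ring, leading to poor facial selectivity or competing conjugate reduction, because ring strain can distort the half-chair. Fallback: reagent-controlled reduction before desilylation. Starting from 27, Corey–Bakshi–Shibata reduction with (S)-2-methyl-CBS-oxazaborolidine and BH3·SMe2 gives the allylic alcohol F10 if the alkenyl arm acts as the larger ketone substituent; otherwise the enantiomeric catalyst is used. HF·pyridine then removes the C9 silyl group and rejoins the route at 30.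

**Step 19.** The tartrate-controlled epoxidation may be slow or mismatched with the ring's own facial bias, and the Lewis-acidic titanium may promote transannular opening of the epoxide by the C2=C3 alkene or acetate exchange. Fallback: epoxidise at the aldehyde oxidation level under substrate control. Starting from 32, MnO2 oxidation gives the enal F11, and nucleophilic (Weitz–Scheffer) epoxidation with t-BuOOH and 1,8-diazabicyclo[5.4.0]undec-7-ene, from the exposed face of the ring, leads directly to 34.

## Further compounds

F1 | step 14 | (1S,2R,3aR,8aS)-2-[(tert-butyldimethylsilyl)oxy]-3a-{[(tert-butyldiphenylsilyl)oxy]methyl}-8a-hydroxy-7-methyl-1-(propan-2-yl)-2,3,3a,5,6,8a-hexahydroazulen-4(1H)-one (C6 ketone of 24) | O[C@]12C=C(C)CCC(=O)[C@@]1(CO[Si](c3ccccc3)(c3ccccc3)C(C)(C)C)C[C@@H](O[Si](C)(C)C(C)(C)C)[C@@H]2C(C)C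
F2 | step 14 | C6 enol triflate of dienone 27 (trifluoromethanesulfonyloxy on C6, ring-cis C6=C7) | O=C1/C=C(/C)CC/C(OS(=O)(=O)C(F)(F)F)=C(CO[Si](c2ccccc2)(c2ccccc2)C(C)(C)C)\C[C@@H](O[Si](C)(C)C(C)(C)C)[C@@H]1C(C)C
F3 | step 9 | C6 (carbinol) epimer of 20 | I/C=C(/C)CC[C@H](O)[C@@]1(C(=O)OC)C[C@@H](O[Si](C)(C)C(C)(C)C)[C@H](C(C)C)C1=O
F4 | step 9 | C4 epimer of 22 | O[C@]12C=C(C)CC[C@H](O)[C@@]1(C(=O)OC)C[C@@H](O[Si](C)(C)C(C)(C)C)[C@@H]2C(C)C
F5 | step 9 | methyl 2-[(tert-butyldimethylsilyl)oxy]-8a-hydroxy-7-methyl-4-oxo-1-(propan-2-yl)octahydroazulene-3a-carboxylate (C4 ketone of 22) | O[C@]12C=C(C)CCC(=O)[C@@]1(C(=O)OC)C[C@@H](O[Si](C)(C)C(C)(C)C)[C@@H]2C(C)C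
F6 | step 10 | triethylsilyl ether of 20 | I/C=C(/C)CC[C@@H](O[Si](CC)(CC)CC)[C@@]1(C(=O)OC)C[C@@H](O[Si](C)(C)C(C)(C)C)[C@H](C(C)C)C1=O
F7 | step 10 | 4-O-triethylsilyl ether of 22 | O[C@]12C=C(C)CC[C@@H](O[Si](CC)(CC)CC)[C@@]1(C(=O)OC)C[C@@H](O[Si](C)(C)C(C)(C)C)[C@@H]2C(C)C
F8 | step 4 | (2S,3R)-3-[(tert-butyldimethylsilyl)oxy]-6-methoxy-6-oxo-2-(propan-2-yl)hexanoic acid | COC(=O)CC[C@@H](O[Si](C)(C)C(C)(C)C)[C@@H](C(=O)O)C(C)C
F9 | step 4 | dimethyl (2S,3R)-3-[(tert-butyldimethylsilyl)oxy]-2-(propan-2-yl)hexanedioate | COC(=O)CC[C@@H](O[Si](C)(C)C(C)(C)C)[C@@H](C(=O)OC)C(C)C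
F10 | step 16 | (1S,2Z,6E,9R,10R)-9-[(tert-butyldimethylsilyl)oxy]-7-{[(tert-butyldiphenylsilyl)oxy]methyl}-3-methyl-10-(propan-2-yl)cyclodeca-2,6-dien-1-ol | O[C@H]1/C=C(/C)CC/C=C(CO[Si](c2ccccc2)(c2ccccc2)C(C)(C)C)\C[C@@H](O[Si](C)(C)C(C)(C)C)[C@@H]1C(C)C
F11 | step 19 | (1S,2Z,6E,9R,10S)-7-formyl-3-methyl-10-(propan-2-yl)cyclodeca-2,6-diene-1,9-diyl diacetate | CC(=O)O[C@H]1/C=C(/C)CC/C=C(C=O)\C[C@@H](OC(C)=O)[C@@H]1C(C)C
A1 | alternative 1 | ten-membered isopropenyl triol | O[C@H]1/C=C(/C)CC/C=C(CO)\C[C@@H](O)[C@@H]1C(C)=C
A2 | alternative 1 | thirteen-membered bis-allylic ether | O1C/C=C(/C)CC/C=C(CO)\C[C@@H](O)/C=C(\C)C1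
A3 | alternative 2 | ten-membered homoallylic alcohol with exocyclic methylene on C7 | CC(C)(C)[Si](C)(C)O[C@H]1/C=C(/C)CC[C@@H](O[Si](CC)(CC)CC)C(=C)C[C@@H](O)[C@@H]1C(C)C
A4 | alternative 2 | open-chain aldehyde allylic chloride | O=C[C@H](C(C)C)[C@@H](O[Si](C)(C)C(C)(C)C)/C=C(/C)CC[C@@H](O[Si](CC)(CC)CC)C(=C)CCl
A5 | alternative 3 | ten-membered diene acetonide | CC1(C)O[C@H]2/C=C(/C)CC/C=C(CO[Si](C)(C)C(C)(C)C)\C[C@@H](O1)[C@@H]2C(C)C
A6 | alternative 3 | eleven-membered sulfone acetonide | CC1(C)O[C@H]2CS(=O)(=O)C(C)CC/C=C(CO[Si](C)(C)C(C)(C)C)\C[C@@H](O1)[C@@H]2C(C)C
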